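## Retrosynthetic overview

1. Feature: the acyl part is an unbranched C28 chain in which the ester carbonyl C1 is followed only by CH2 groups. The strategy rests on the C1–C2–C3 segment, specifically the C2–C3 bond one methylene away from the ester carbonyl, where a two-carbon malonyl unit can be joined to a C26 acyl unit.
2. Functional-group level: the C3 methylene is traced back through the C2=C3 enoate and the C3 carbinol to a C3 ketone, 2-phenylethyl 3-oxooctacosanoate.
3. Key disconnection (C2–C3): the 3-oxo ester is split into hexacosanoyl imidazolide (C3–C28) and the magnesium enolate of mono 2-phenylethyl malonate (C1, C2 and the whole O–CH2–CH2–C6H5 group). The two are joined with loss of CO2.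
4. Precursors: the imidazolide comes from hexacosanoic acid and CDI, and the half-ester from Meldrum's acid and 2-phenylethanol, so the C1–O ester bond is made on the small fragment.
5. Rings: the only ring, the benzene ring, is bought with 2-phenylethanol. No ring is formed at any stage and the target has no stereocentre.

Key step: step 3

Assumption: "phenylethyl" is read as 2-phenylethyl (O–CH2–CH2–Ph), as the SMILES shows. The target carries no stereocentre and no C=C bond, so it needs no descriptor.

## Route

**Step 1**
Reactants: 1 hexacosanoic acid
Product: 3 1-(1H-imidazol-1-yl)hexacosan-1-one (hexacosanoyl imidazolide), via mixed acyl imidazolecarboxylate anhydride 2 (not isolated)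
Conditions: CDI (1.1 equiv), THF, 45 °C, 2 h, N2; cool to 0 °C, filter under N2
Reagents that add atoms: 1,1'-carbonyldiimidazole (CDI), O=C(n1ccnc1)n1ccnc1
Why: Carboxyl activation by acyl transfer with CDI (imidazolide synthesis), in which the acid attacks CDI, the released imidazole attacks the acyl carbon of anhydride 2 and loss of CO2 drives the reaction, while warm THF keeps the waxy acid dissolved and cooling should let the long-chain imidazolide crystallise free of imidazole and surplus CDI.

**Step 2**
Reactants: 4 Meldrum's acid (2,2-dimethyl-1,3-dioxane-4,6-dione); 5 2-phenylethanol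
Product: 6 3-oxo-3-(2-phenylethoxy)propanoic acid (mono 2-phenylethyl malonate)
Conditions: PhMe, 110 °C, 6 h; aq NaHCO3 extraction, then HCl to pH 2
Reagents that add atoms: none
Why: Alcoholysis of Meldrum's acid, in which the primary alcohol opens the highly electrophilic cyclic acylal at one carbonyl and acetone is expelled, so exactly one ester and one free acid result and the product can be purified by acid–base extraction.

**Step 3**
Reactants: 3 hexacosanoyl imidazolide; 6 mono 2-phenylethyl malonate
Product: 10 2-phenylethyl 3-oxooctacosanoate, via magnesium malonate enolate 7 (not isolated), via acylated magnesium malonate 8 (not isolated), via magnesium oxo ester enolate 9 (not isolated)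
Conditions: 6 (2 equiv), MgCl2 (anhydrous, 2 equiv), Et3N (4 equiv), THF/MeCN, 0 °C → rt, 2 h; then 3 in THF, 45 °C, 16 h; 1 M HCl
Reagents that add atoms: magnesium chloride, [Mg+2].[Cl-].[Cl-] (Mg and Cl are held only in 7, 8 and 9 and leave at the acid quench; none of its atoms stays in 10)
Why: MgCl2 and Et3N turn 6 into its carboxylate and then into the chelated enolate 7, because divalent magnesium binds both carbonyl oxygens and acidifies the C2 protons (soft enolisation). C2 of 7 attacks the carbonyl carbon of 3, imidazole leaves from the tetrahedral adduct, and the new C2–C3 bond stands in the acylated malonate 8. The carboxylate of 8 now lies beta to a ketone and an ester, so it loses CO2 to give the chelated enolate 9, which the acid quench protonates to 10, and the escape of gas makes the condensation irreversible. The closest known reaction type is the decarboxylative Claisen condensation of magnesium malonate half-esters with acyl imidazolides (Masamune–Brooks reaction), the flask counterpart of the condensing step of fatty-acid chain elongation. No ring is closed and no stereocentre is formed. The step needs C- over O-acylation and a single acylation: magnesium ties up the oxygens of 7 and leaves C2 as the nucleophilic site, 9 is a stabilised chelated enolate too weak to attack a second imidazolide, and the phenethyl ester and the unfunctionalised C25 tail offer no competing site.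

**Step 4**
Reactants: 10 2-phenylethyl 3-oxooctacosanoate
Product: 11 2-phenylethyl 3-hydroxyoctacosanoate (racemic)
Conditions: NaBH4 (1 equiv), THF/i-PrOH, 0 °C → rt; then H2O
Reagents that add atoms: none
Why: Chemoselective borohydride reduction of the ketone of a 3-oxo ester (the ketoreductase counterpart), in which NaBH4 attacks the ketone much faster than the ester, the hindered co-solvent avoids ester exchange, and the new C3 carbinol centre forms as a racemate without need of control because step 5 erases it.

**Step 5**
Reactants: 11 2-phenylethyl 3-hydroxyoctacosanoate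
Product: 13 2-phenylethyl (E)-octacos-2-enoate, via 3-mesyloxy ester 12 (not isolated)
Conditions: MsCl (1.5 equiv), Et3N (2 equiv), CH2Cl2, 0 °C, 1 h; then DBU (2.5 equiv), rt, 12 h
Reagents that add atoms: methanesulfonyl chloride, CS(=O)(=O)Cl (its atoms are held only in 12 and leave again in the elimination; none stays in 13)
Why: Mesylation followed by E1cB elimination (the dehydratase counterpart), in which the C3 mesylate sits beta to the ester so that DBU removes an acidic C2 proton and expels mesylate to give the conjugated E-enoate, and any Z or 3-enoate isomer would converge on the same product in step 6.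

**Step 6**
Reactants: 13 2-phenylethyl (E)-octacos-2-enoate
Product: 14 2-phenylethyl octacosanoate (phenylethyl n-octacosanoate)
Conditions: H2 (1 atm), Pd/C (10 wt% Pd), THF/EtOAc, 40 °C
Reagents that add atoms: none
Why: Heterogeneous catalytic hydrogenation of the conjugated C2=C3 bond (the enoyl reductase counterpart), in which a disubstituted enoate takes up H2 readily on Pd, the benzene ring is inert at this pressure, and the ester O–CH2 bond is homobenzylic rather than benzylic, so no hydrogenolysis is expected.

## Compound list

1 | hexacosanoic acid (cerotic acid) | CCCCCCCCCCCCCCCCCCCCCCCCCC(=O)O | starting material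
2 | hexacosanoic 1H-imidazole-1-carboxylic anhydride (not isolated) | CCCCCCCCCCCCCCCCCCCCCCCCCC(=O)OC(=O)n1ccnc1 | intermediate
3 | 1-(1H-imidazol-1-yl)hexacosan-1-one (hexacosanoyl imidazolide) | CCCCCCCCCCCCCCCCCCCCCCCCCC(=O)n1ccnc1 | intermediate
4 | Meldrum's acid (2,2-dimethyl-1,3-dioxane-4,6-dione) | CC1(C)OC(=O)CC(=O)O1 | starting material
5 | 2-phenylethanol | OCCc1ccccc1 | starting material
6 | 3-oxo-3-(2-phenylethoxy)propanoic acid (mono 2-phenylethyl malonate) | OC(=O)CC(=O)OCCc1ccccc1 | intermediate
7 | magnesium salt of the carboxylate-enolate dianion of 6, O,O-chelated (not isolated) | [Mg+2].[O-]C(=O)C=C([O-])OCCc1ccccc1 | intermediate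
8 | chloromagnesium 2-hexacosanoyl-3-oxo-3-(2-phenylethoxy)propanoate, the C-acylated malonate, C2 transient and racemic (not isolated) | CCCCCCCCCCCCCCCCCCCCCCCCCC(=O)C(C(=O)[O-])C(=O)OCCc1ccccc1.[Mg+2].[Cl-] | intermediate
9 | chloromagnesium enolate of 2-phenylethyl 3-oxooctacosanoate, O,O-chelated (not isolated) | CCCCCCCCCCCCCCCCCCCCCCCCCC([O-])=CC(=O)OCCc1ccccc1.[Mg+2].[Cl-] | intermediate
10 | 2-phenylethyl 3-oxooctacosanoate | CCCCCCCCCCCCCCCCCCCCCCCCCC(=O)CC(=O)OCCc1ccccc1 | intermediate
11 | 2-phenylethyl 3-hydroxyoctacosanoate, racemic at C3 | CCCCCCCCCCCCCCCCCCCCCCCCCC(O)CC(=O)OCCc1ccccc1 | intermediate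
12 | 2-phenylethyl 3-(methylsulfonyloxy)octacosanoate, racemic at C3 (not isolated) | CCCCCCCCCCCCCCCCCCCCCCCCCC(CC(=O)OCCc1ccccc1)OS(C)(=O)=O | intermediate
13 | 2-phenylethyl (E)-octacos-2-enoate | CCCCCCCCCCCCCCCCCCCCCCCCC/C=C/C(=O)OCCc1ccccc1 | intermediate
14 | 2-phenylethyl octacosanoate (phenylethyl n-octacosanoate), achiral | CCCCCCCCCCCCCCCCCCCCCCCCCCCC(=O)OCCc1ccccc1 | target

## Step count and risks

Total step count: 6.
Longest linear sequence: 5 steps (steps 1, 3, 4, 5, 6, or equally steps 2, 3, 4, 5, 6).

**Step 3 (key step).**
- Risk: the waxy imidazolide and the heterogeneous magnesium enolate may meet too slowly. Adventitious moisture could then hydrolyse the acyl donor, or the half-ester could simply decarboxylate without being acylated.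
- Fallback: it sets out from 1, 4 and 5 and comes back to the route at 10.
- Acid 1 is coupled with Meldrum's acid 4 (DCC, DMAP, CH2Cl2/THF, 0 °C → rt) to give 5-(1-hydroxyhexacosylidene)-2,2-dimethyl-1,3-dioxane-4,6-dione F1.
- Heating this compound with alcohol 5 in toluene at reflux releases hexacosanoylketene F2, which the alcohol traps to give 10.
- The same C2–C3 bond is made, again by acylation of a malonyl unit with later loss of CO2, but in homogeneous solution and without a magnesium enolate.

**Step 5.**
- Risk: elimination may be sluggish or incomplete on a poorly soluble substrate. Substitution at C3 by chloride, or attack of the base on the ester, may compete.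
- Fallback: it sets out from 11 and comes back at 14, leaving out 13 and step 6.
- It is a Barton–McCombie deoxygenation. Treatment of 11 with 1,1'-thiocarbonyldiimidazole and DMAP in THF at reflux gives 2-phenylethyl 3-[(1H-imidazol-1-ylcarbonothioyl)oxy]octacosanoate F3.
- Bu3SnH with AIBN in toluene at 90 °C then replaces the C3–O bond by C3–H through the secondary C3 radical.

**Step 4.**
- Risk: over-reduction of the ester through the boron-chelated 3-hydroxy ester, ester exchange with the alcohol co-solvent, or stalling because the substrate precipitates in the cold.
- Fallback: it sets out from 10 and comes back at 14, leaving out 11 to 13.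
- It removes the ketone oxygen without a hydride reagent. Ethane-1,2-dithiol and BF3·OEt2 in CH2Cl2 convert the ketone into 2-phenylethyl (2-pentacosyl-1,3-dithiolan-2-yl)acetate F4.
- Raney Ni in THF (Mozingo desulfurisation) then exchanges both C–S bonds for C–H bonds.

## Further compounds

F1 | step 3 | 5-(1-hydroxyhexacosylidene)-2,2-dimethyl-1,3-dioxane-4,6-dione | CCCCCCCCCCCCCCCCCCCCCCCCCC(O)=C1C(=O)OC(C)(C)OC1=O
F2 | step 3 | hexacosanoylketene (3-oxooctacos-1-en-1-one) | CCCCCCCCCCCCCCCCCCCCCCCCCC(=O)C=C=O
F3 | step 5 | 2-phenylethyl 3-[(1H-imidazol-1-ylcarbonothioyl)oxy]octacosanoate, racemic at C3 | CCCCCCCCCCCCCCCCCCCCCCCCCC(CC(=O)OCCc1ccccc1)OC(=S)n1ccnc1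
F4 | step 4 | 2-phenylethyl (2-pentacosyl-1,3-dithiolan-2-yl)acetate | CCCCCCCCCCCCCCCCCCCCCCCCCC1(CC(=O)OCCc2ccccc2)SCCS1
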